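**Retrosynthetic overview**
- The ring B aryl–alkenyl bond is cut last: the target comes from an aryl bromide and (E)-3-(tributylstannyl)prop-2-en-1-ol by Stille coupling, and the C7 acetate comes from the C7 alcohol.
- The C9 methyl group is traced back through CH2OTs and CH2OH to an ethyl ester, so C9 enters as an ester carbon.
- The strategy rests on C8 being the hub of the chain: it is bonded to the phenol oxygen O4' of ring B, to the carbinol carbon C7 on ring A and to C9. Cutting C8–O4' and C7–C8 together leaves a carbene carbon (ethyl diazoacetate), the ring B phenol and the ring A aldehyde, which are joined in one pot through a rhodium carbene, an oxonium ylide and a zirconium–binaphthol-bound aldehyde; this sets C7 and C8.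
- No ring is formed: rings A and B are bought as 3,4,5-trimethoxybenzaldehyde and 4-bromo-2,6-dimethoxyphenol.

Key step: step 1

Assumption: the (R)-antipode of 3,3'-diiodo-BINOL is written for the zirconium complex; the sense of induction with a phenol and an unsubstituted diazoacetate has to be fixed in a first run, and the (S)-ligand is used instead if the adduct proves to be the enantiomer.

**Step 1**
Reactants: 1 4-bromo-2,6-dimethoxyphenol; 2 ethyl diazoacetate; 3 3,4,5-trimethoxybenzaldehyde
Product: 5 ethyl (2S,3R)-2-(4-bromo-2,6-dimethoxyphenoxy)-3-hydroxy-3-(3,4,5-trimethoxyphenyl)propanoate, via protic oxonium ylide 4 (not isolated)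
Conditions: Rh2(OAc)4 (2 mol%), Zr(OBu)4 (15 mol%), (R)-3,3'-diiodo-BINOL (18 mol%), 4 Å MS, CH2Cl2, 0 °C; 1 and 2 added to 3 and the catalysts over 4 h by syringe pump
Reagents that add atoms: none
Why: Proposed new method: Rh2(OAc)4 should take nitrogen out of 2 to give the rhodium carbene, to whose carbon (the later C8) the phenol oxygen of 1 adds, forming the C8–O4' bond and the protic oxonium ylide 4, which is in equilibrium with its enol and is a carbon nucleophile at C8. Before the 1,2-proton shift completes a plain O–H insertion, this nucleophile should add to the carbonyl carbon of 3 held on the chiral Lewis acid made from Zr(OBu)4 and 3,3'-diiodo-BINOL, which forms C7–C8 in an aldol-type step; no ring closes. The closest known reaction type is the three-component coupling of aryl diazoacetates, alcohols and aldehydes by oxonium ylide trapping under Rh2(OAc)4 and a zirconium–binaphthol co-catalyst, extended here to an acceptor-only diazoacetate and a 2,6-disubstituted phenol. C7 should be set by the binaphthol, whose 3,3'-iodine atoms shield one face of the zirconium-bound aldehyde, and C8 by the compact hydrogen-bonded arrangement of ylide and aldehyde at the metal, which should favour the syn (2S,3R) adduct that becomes threo (7R,8R) once C9 is a methyl group. The step needs trapping ahead of the proton shift, syn over anti addition and one aldehyde face; the two ortho methoxy groups of 1 make the ylide oxygen electron-rich and can hold its proton by a hydrogen bond, and the weakly electrophilic aldehyde 3 should react only when activated at zirconium, so the racemic background addition should be slow. Slow addition of 1 and 2 keeps the carbene concentration low and should suppress carbene dimerisation.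

**Step 2**
Reactants: 5 ethyl (2S,3R)-2-(4-bromo-2,6-dimethoxyphenoxy)-3-hydroxy-3-(3,4,5-trimethoxyphenyl)propanoate
Product: 6 (1R,2R)-2-(4-bromo-2,6-dimethoxyphenoxy)-1-(3,4,5-trimethoxyphenyl)propane-1,3-diol
Conditions: LiBH4 (2.5 equiv), THF, MeOH (2 equiv), 0 °C to rt; aq NH4Cl
Reagents that add atoms: none
Why: Borohydride reduction of the ester, activated by its α-aryloxy group, should give the primary alcohol while the weakly basic hydride leaves the aryl bromide alone and avoids retro-aldol cleavage, so C7 and C8 keep their configuration.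

**Step 3**
Reactants: 6 (1R,2R)-2-(4-bromo-2,6-dimethoxyphenoxy)-1-(3,4,5-trimethoxyphenyl)propane-1,3-diol
Product: 7 (2R,3R)-2-(4-bromo-2,6-dimethoxyphenoxy)-3-hydroxy-3-(3,4,5-trimethoxyphenyl)propyl 4-methylbenzenesulfonate
Conditions: TsCl (1.1 equiv), pyridine, CH2Cl2, 0 °C
Reagents that add atoms: 4-methylbenzenesulfonyl chloride, Cc1ccc(cc1)S(Cl)(=O)=O
Why: Selective tosylation by steric differentiation: the unhindered primary C9 hydroxyl should react well ahead of the secondary benzylic C7 hydroxyl, which is flanked by ring A and the aryloxy-bearing C8.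

**Step 4**
Reactants: 7 (2R,3R)-2-(4-bromo-2,6-dimethoxyphenoxy)-3-hydroxy-3-(3,4,5-trimethoxyphenyl)propyl 4-methylbenzenesulfonate
Product: 8 (1R,2R)-2-(4-bromo-2,6-dimethoxyphenoxy)-1-(3,4,5-trimethoxyphenyl)propan-1-ol
Conditions: LiEt3BH (3.5 equiv, 1 M in THF), THF, 0 °C to rt; aq NH4Cl
Reagents that add atoms: none
Why: SN2 displacement of the primary tosylate by the strong hydride donor LiEt3BH (Super-Hydride reduction of a sulfonate) should turn C9 into the methyl group, while the C7 hydroxyl sits in the flask as a triethylborane-bound lithium alkoxide that is a poor nucleophile for oxetane closure and the aryl bromide is inert at this temperature; no stereocentre is touched.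

**Step 5**
Reactants: 8 (1R,2R)-2-(4-bromo-2,6-dimethoxyphenoxy)-1-(3,4,5-trimethoxyphenyl)propan-1-ol
Product: 9 (1R,2R)-2-(4-bromo-2,6-dimethoxyphenoxy)-1-(3,4,5-trimethoxyphenyl)propyl acetate
Conditions: Ac2O (2 equiv), pyridine, DMAP (5 mol%), CH2Cl2, rt
Reagents that add atoms: acetic anhydride, CC(=O)OC(C)=O
Why: DMAP-catalysed acylation of the secondary benzylic alcohol occurs at oxygen, so C7 keeps its configuration.

**Step 6**
Reactants: 9 (1R,2R)-2-(4-bromo-2,6-dimethoxyphenoxy)-1-(3,4,5-trimethoxyphenyl)propyl acetate; 10 (E)-3-(tributylstannyl)prop-2-en-1-ol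
Product: 11 (1R,2R)-2-{4-[(E)-3-hydroxyprop-1-en-1-yl]-2,6-dimethoxyphenoxy}-1-(3,4,5-trimethoxyphenyl)propyl acetate
Conditions: Pd(PPh3)4 (5 mol%), toluene, degassed, 100 °C; aq KF work-up
Reagents that add atoms: none
Why: Stille coupling: zerovalent palladium inserts into the aryl C–Br bond, which has no ortho substituent, the alkenyl group is transferred from tin with retention of the (E) geometry, and reductive elimination under neutral conditions should leave the acetate, the free allylic hydroxyl and both stereocentres untouched.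

**Compound list**
1 | 4-bromo-2,6-dimethoxyphenol | COc1cc(Br)cc(OC)c1O | starting material
2 | ethyl diazoacetate | CCOC(=O)C=[N+]=[N-] | starting material
3 | 3,4,5-trimethoxybenzaldehyde | COc1cc(C=O)cc(OC)c1OC | starting material
4 | protic oxonium ylide from 1 and the carbene of 2 (ethyl 2-[(4-bromo-2,6-dimethoxyphenyl)oxonio]acetate C-ylide) | CCOC(=O)[CH-][OH+]c1c(OC)cc(Br)cc1OC | intermediate
5 | ethyl (2S,3R)-2-(4-bromo-2,6-dimethoxyphenoxy)-3-hydroxy-3-(3,4,5-trimethoxyphenyl)propanoate | COc1cc([C@@H](O)[C@@H](C(=O)OCC)Oc2c(OC)cc(Br)cc2OC)cc(OC)c1OC | intermediate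
6 | (1R,2R)-2-(4-bromo-2,6-dimethoxyphenoxy)-1-(3,4,5-trimethoxyphenyl)propane-1,3-diol | COc1cc([C@@H](O)[C@@H](CO)Oc2c(OC)cc(Br)cc2OC)cc(OC)c1OC | intermediate
7 | (2R,3R)-2-(4-bromo-2,6-dimethoxyphenoxy)-3-hydroxy-3-(3,4,5-trimethoxyphenyl)propyl 4-methylbenzenesulfonate | COc1cc([C@@H](O)[C@@H](COS(=O)(=O)c3ccc(C)cc3)Oc2c(OC)cc(Br)cc2OC)cc(OC)c1OC | intermediate
8 | (1R,2R)-2-(4-bromo-2,6-dimethoxyphenoxy)-1-(3,4,5-trimethoxyphenyl)propan-1-ol | COc1cc([C@@H](O)[C@@H](C)Oc2c(OC)cc(Br)cc2OC)cc(OC)c1OC | intermediate
9 | (1R,2R)-2-(4-bromo-2,6-dimethoxyphenoxy)-1-(3,4,5-trimethoxyphenyl)propyl acetate | COc1cc([C@@H](OC(C)=O)[C@@H](C)Oc2c(OC)cc(Br)cc2OC)cc(OC)c1OC | intermediate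
10 | (E)-3-(tributylstannyl)prop-2-en-1-ol | CCCC[Sn](CCCC)(CCCC)/C=C/CO | starting material
11 | (1R,2R)-2-{4-[(E)-3-hydroxyprop-1-en-1-yl]-2,6-dimethoxyphenoxy}-1-(3,4,5-trimethoxyphenyl)propyl acetate | COc1cc([C@@H](OC(C)=O)[C@@H](C)Oc2c(OC)cc(/C=C/CO)cc2OC)cc(OC)c1OC | target

**Step count**
Total steps: 6. Longest linear sequence: 6 steps (1, 2 and 3 to 11).

**Steps most likely to fail**

Step 1 (Proposed new method). The proton shift in the ylide may outrun addition to the aldehyde, so that plain O–H insertion dominates. The phenol may also exchange onto zirconium and loosen the binaphthol, which would erode the syn/anti and facial selectivity. The fallback is an Evans glycolate aldol; it sets out from 1 and comes back to the route at 6. Phenol 1 would be O-alkylated with bromoacetic acid (NaOH, water, reflux) to 2-(4-bromo-2,6-dimethoxyphenoxy)acetic acid F1. The acid would be activated as its pivalic mixed anhydride (PivCl, Et3N, THF, −20 °C) and joined to lithiated (S)-4-benzyloxazolidin-2-one to give (S)-4-benzyl-3-[2-(4-bromo-2,6-dimethoxyphenoxy)acetyl]oxazolidin-2-one F2. Its (Z)-boron enolate (Bu2BOTf, i-Pr2NEt, CH2Cl2, −78 °C) should add to aldehyde 3 through a chair transition state to give the syn adduct (S)-4-benzyl-3-[(2S,3R)-2-(4-bromo-2,6-dimethoxyphenoxy)-3-hydroxy-3-(3,4,5-trimethoxyphenyl)propanoyl]oxazolidin-2-one F3, in which the auxiliary sets both C7 and C8. LiBH4 in wet THF would then remove the auxiliary reductively and give diol 6 directly, so that steps 1 and 2 are replaced.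

Step 4. The C7 alkoxide may displace the tosylate intramolecularly (oxetane closure), hydride may attack at sulfur and return the diol, or the SN2 reaction may be slow at C9 next to the branched, oxygen-bearing C8. The fallback replaces hydride displacement by a radical reduction; it sets out from 7 and comes back at 8. Finkelstein exchange (NaI, acetone, reflux) would convert 7 into (1R,2S)-2-(4-bromo-2,6-dimethoxyphenoxy)-3-iodo-1-(3,4,5-trimethoxyphenyl)propan-1-ol F4; the descriptor at C8 changes only because iodine raises the rank of C9. The C–I bond would then be reduced in a radical chain (Bu3SnH 1.1 equiv, Et3B/air, toluene, rt, tin hydride kept concentrated) to 8. Iodine abstraction from the alkyl iodide should be far faster than bromine abstraction from the aryl bromide, and no alkoxide is present, so oxetane closure is excluded.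

Step 6. Oxidative addition into the electron-rich aryl bromide may be slow, so that protodestannylation or homocoupling of the stannane takes over, and tin residues may be hard to remove from the polar product. The fallback uses a protected boron partner; it sets out from 9 and comes back at 11. Suzuki–Miyaura coupling of 9 with commercial (E)-2-[3-(tert-butyldimethylsilyloxy)prop-1-enyl]-4,4,5,5-tetramethyl-1,3,2-dioxaborolane, CC(C)(C)[Si](C)(C)OC/C=C/B1OC(C)(C)C(C)(C)O1, (Pd(OAc)2, SPhos, K3PO4, dioxane with 2 equiv water, 80 °C) would give (1R,2R)-2-{4-[(E)-3-(tert-butyldimethylsilyloxy)prop-1-en-1-yl]-2,6-dimethoxyphenoxy}-1-(3,4,5-trimethoxyphenyl)propyl acetate F5. HF·pyridine in THF at 0 °C would then free the allylic alcohol and give 11 without touching the acetate.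

**Further compounds**
F1 | step 1 | 2-(4-bromo-2,6-dimethoxyphenoxy)acetic acid | COc1cc(Br)cc(OC)c1OCC(=O)O
F2 | step 1 | (S)-4-benzyl-3-[2-(4-bromo-2,6-dimethoxyphenoxy)acetyl]oxazolidin-2-one | COc1cc(Br)cc(OC)c1OCC(=O)N1[C@@H](Cc2ccccc2)COC1=O
F3 | step 1 | (S)-4-benzyl-3-[(2S,3R)-2-(4-bromo-2,6-dimethoxyphenoxy)-3-hydroxy-3-(3,4,5-trimethoxyphenyl)propanoyl]oxazolidin-2-one | COc1cc([C@@H](O)[C@@H](C(=O)N3[C@@H](Cc4ccccc4)COC3=O)Oc2c(OC)cc(Br)cc2OC)cc(OC)c1OC
F4 | step 4 | (1R,2S)-2-(4-bromo-2,6-dimethoxyphenoxy)-3-iodo-1-(3,4,5-trimethoxyphenyl)propan-1-ol | COc1cc([C@@H](O)[C@@H](CI)Oc2c(OC)cc(Br)cc2OC)cc(OC)c1OC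
F5 | step 6 | (1R,2R)-2-{4-[(E)-3-(tert-butyldimethylsilyloxy)prop-1-en-1-yl]-2,6-dimethoxyphenoxy}-1-(3,4,5-trimethoxyphenyl)propyl acetate | COc1cc([C@@H](OC(C)=O)[C@@H](C)Oc2c(OC)cc(/C=C/CO[Si](C)(C)C(C)(C)C)cc2OC)cc(OC)c1OC
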